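**Plan**
- Retrosynthesis: the four phenols are masked as methoxymethyl (MOM) ethers and the carboxyl group on C1 of ring B is taken back to a formyl group; the ester C=O carbon (on ring A) and that formyl carbon are then rejoined as a C=C bond.
- Enabling feature: these two carbonyl carbons are bridged by the ester oxygen, the CH2 group and C6–C1 of ring B, so the rejoined double bond is C3=C4 of a six-membered cyclic enol ether, a 3-aryl-1H-isochromene (O2, C1H2, C8a, C4a, C4, C3).
- The isochromene is cut at O2–C3 and C1–H (6-endo oxycyclisation of an o-alkynylbenzaldehyde with hydride capture) and the alkyne at its C(sp)–C(aryl, ring B) bond (Sonogashira), giving a ring A arylacetylene and a ring B o-iodobenzaldehyde.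
- Forward: the ring B piece (4 steps from 3,5-dihydroxy-4-methylbenzoic acid) and the ring A piece (3 steps from 2,5-dimethylresorcinol) are joined, the pyran ring is closed and then opened again by ozonolysis; aldehyde oxidation and acetal removal finish.
- Stereochemistry: the target has no stereocentre and no stereogenic double bond, so none has to be set.

Key step: step 10

Remark: the only stereogenic centre on the route is the hemiperacetal carbon of a transient hydroperoxide in the key step, formed as a racemate and destroyed in the same flask.

**Step 1**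
Reactants: 1 3,5-dihydroxy-4-methylbenzoic acid
Product: 2 methoxymethyl 3,5-bis(methoxymethoxy)-4-methylbenzoate
Conditions: NaH (3.3 equiv), MOMCl (3.5 equiv), DMF, 0 °C → rt
Reagents that add atoms: chloromethyl methyl ether, COCCl
Why: Williamson-type O-alkylation of the carboxylate and both phenoxides by the highly reactive α-chloro ether masks all three acidic groups in one operation.

**Step 2**
Reactants: 2 methoxymethyl 3,5-bis(methoxymethoxy)-4-methylbenzoate
Product: 3 [3,5-bis(methoxymethoxy)-4-methylphenyl]methanol
Conditions: LiAlH4, THF, 0 °C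
Reagents that add atoms: none
Why: LiAlH4 reduces the methoxymethyl ester through the aldehyde to the benzylic alcohol (hydride reduction of an ester), while the aryl methoxymethyl ethers, being acetals, are inert to hydride.

**Step 3**
Reactants: 3 [3,5-bis(methoxymethoxy)-4-methylphenyl]methanol
Product: 4 [2-iodo-3,5-bis(methoxymethoxy)-4-methylphenyl]methanol
Conditions: NIS (1.05 equiv), MeCN, 0 °C → rt, dark
Reagents that add atoms: N-iodosuccinimide, O=C1CCC(=O)N1I
Why: Electrophilic aromatic iodination: the only free ring positions, C2 and C6, are equivalent and each lies ortho to one and para to the other methoxymethoxy group, so one equivalent of NIS under neutral conditions should give a single mono-iodide without acid that would endanger the acetals.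

**Step 4**
Reactants: 4 [2-iodo-3,5-bis(methoxymethoxy)-4-methylphenyl]methanol
Product: 5 2-iodo-3,5-bis(methoxymethoxy)-4-methylbenzaldehyde
Conditions: MnO2 (activated, 15 equiv), CH2Cl2, rt
Reagents that add atoms: none
Why: Activated MnO2 oxidises benzylic alcohols selectively to aldehydes without over-oxidation and leaves the aryl iodide and the acetals untouched.

**Step 5**
Reactants: 6 2,5-dimethylresorcinol (2,5-dimethylbenzene-1,3-diol)
Product: 8 2,4-dihydroxy-3,6-dimethylbenzaldehyde, via aryl iminium chloride 7 (not isolated)
Conditions: POCl3 (1.2 equiv), DMF, MeCN, 0 °C → rt; then H2O, 50 °C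
Reagents that add atoms: N,N-dimethylformamide, CN(C)C=O (formyl carbon); water, O (carbonyl oxygen)
Why: Vilsmeier–Haack formylation: the chloroiminium ion attacks C4 (equivalent to C6), ortho to one hydroxyl and para to the other, and hydrolysis of iminium salt 7 (and of any aryl formate) should release the aldehyde as a single regioisomer.

**Step 6**
Reactants: 8 2,4-dihydroxy-3,6-dimethylbenzaldehyde
Product: 9 2,4-bis(methoxymethoxy)-3,6-dimethylbenzaldehyde
Conditions: NaH (2.4 equiv), MOMCl (2.5 equiv), DMF, 0 °C → rt
Reagents that add atoms: chloromethyl methyl ether, COCCl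
Why: Williamson-type alkylation of both phenoxides, with NaH chosen because the hydroxyl next to the formyl group is hydrogen-bonded and flanked by a methyl group.

**Step 7**
Reactants: 9 2,4-bis(methoxymethoxy)-3,6-dimethylbenzaldehyde; 10 dimethyl (1-diazo-2-oxopropyl)phosphonate
Product: 11 2-ethynyl-3,5-bis(methoxymethoxy)-1,4-dimethylbenzene (the ring A arylacetylene; ethynyl flanked by a methoxymethoxy and a methyl group)
Conditions: K2CO3, MeOH/THF, 0 °C → rt
Reagents that add atoms: dimethyl (1-diazo-2-oxopropyl)phosphonate (compound 10), COP(=O)(OC)C(=[N+]=[N-])C(C)=O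
Why: Seyferth–Gilbert homologation in the Ohira–Bestmann variant: methoxide deacetylates 10, the diazomethylphosphonate anion olefinates the non-enolisable aldehyde, and loss of N2 with a 1,2-hydrogen shift gives the terminal alkyne under conditions mild enough for the acetals.

**Step 8**
Reactants: 5 2-iodo-3,5-bis(methoxymethoxy)-4-methylbenzaldehyde; 11 2-ethynyl-3,5-bis(methoxymethoxy)-1,4-dimethylbenzene
Product: 12 2-{[2,4-bis(methoxymethoxy)-3,6-dimethylphenyl]ethynyl}-3,5-bis(methoxymethoxy)-4-methylbenzaldehyde
Conditions: Pd(PPh3)2Cl2 (5 mol %), CuI (10 mol %), Et3N, DMF (degassed), 60 °C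
Reagents that add atoms: none
Why: Sonogashira coupling: oxidative addition of zerovalent palladium into the C–I bond is assisted by the ortho formyl group and the copper acetylide of 11 transfers the alkynyl group, o-iodobenzaldehydes being standard partners whose products carry no nucleophile able to add to the alkyne under these conditions.

**Step 9**
Reactants: 12 2-{[2,4-bis(methoxymethoxy)-3,6-dimethylphenyl]ethynyl}-3,5-bis(methoxymethoxy)-4-methylbenzaldehyde
Product: 13 3-[2,4-bis(methoxymethoxy)-3,6-dimethylphenyl]-5,7-bis(methoxymethoxy)-6-methyl-1H-isochromene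
Conditions: AuCl2(O2CC5H4N) [dichloro(pyridine-2-carboxylato)gold] (5 mol %), Hantzsch ester (diethyl 2,6-dimethyl-1,4-dihydropyridine-3,5-dicarboxylate, 1.1 equiv), ClCH2CH2Cl, rt
Reagents that add atoms: none
Why: Known domino cycloisomerisation/reduction of o-alkynylbenzaldehydes: the π-acidic trivalent gold activates the alkyne, the formyl oxygen closes 6-endo-dig on the alkyne carbon bearing ring A because this gives an aromatic 2-benzopyrylium species on the catalyst, the Hantzsch ester delivers hydride to C1 and protodeauration at C4 releases the 1H-isochromene, the pyridine formed keeping the medium non-acidic for the acetals.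

**Step 10**
Reactants: 13 3-[2,4-bis(methoxymethoxy)-3,6-dimethylphenyl]-5,7-bis(methoxymethoxy)-6-methyl-1H-isochromene
Product: 15 [2-formyl-3,5-bis(methoxymethoxy)-4-methylphenyl]methyl 2,4-bis(methoxymethoxy)-3,6-dimethylbenzoate, via methoxy hydroperoxide 14 (not isolated)
Conditions: O3 (1.0 equiv, dosed to the Sudan Red 7B end point), CH2Cl2/MeOH (4:1), NaHCO3, −78 °C; then Me2S, −78 °C → rt
Reagents that add atoms: ozone, [O-][O+]=O
Why: Ozone adds as a 1,3-dipole across C3=C4, the most electron-rich π bond of 13 (an enol ether conjugated with ring B), and the primary ozonide undergoes cycloreversion in the sense usual for enol ethers, leaving the ester C=O on C3 (the oxygen-bearing carbon, attached to ring A) and a carbonyl oxide on C4. Methanol adds to the carbonyl oxide to give hydroperoxide 14, which Me2S reduces to a hemiacetal that loses methanol to reveal the formyl group; the closest known reaction type is the reductive ozonolysis of cyclic enol ethers (dihydropyrans, benzofurans) to formyl or keto esters. No ring is closed, the pyran ring is opened, and no stereocentre is created in 15 (the hydroperoxide carbon of 14 is racemic and transient). The selectivity needed is chemoselectivity for the enol ether over the two alkoxy-substituted arenes and the benzylic O–CH2 group; it rests on the much faster addition of ozone to the enol ether, on dosing one equivalent at −78 °C, and on each ring becoming carbonyl-substituted and so less oxidisable once cleavage has occurred. Solid NaHCO3 keeps the medium neutral so that the four methoxymethyl ethers survive and the aldehyde is not converted into its dimethyl acetal.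

**Step 11**
Reactants: 15 [2-formyl-3,5-bis(methoxymethoxy)-4-methylphenyl]methyl 2,4-bis(methoxymethoxy)-3,6-dimethylbenzoate
Product: 16 6-({[2,4-bis(methoxymethoxy)-3,6-dimethylbenzoyl]oxy}methyl)-2,4-bis(methoxymethoxy)-3-methylbenzoic acid
Conditions: NaClO2, NaH2PO4, 2-methyl-2-butene (excess), t-BuOH/THF/H2O, 0 °C → rt
Reagents that add atoms: sodium chlorite, [Na+].[O-]Cl=O
Why: Pinnick oxidation: chlorous acid adds to the hindered aldehyde and fragments to the acid, 2-methyl-2-butene removing the HOCl that would otherwise chlorinate the electron-rich rings, while the buffered medium leaves the ester and the acetals intact.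

**Step 12**
Reactants: 16 6-({[2,4-bis(methoxymethoxy)-3,6-dimethylbenzoyl]oxy}methyl)-2,4-bis(methoxymethoxy)-3-methylbenzoic acid
Product: 17 6-{[(2,4-dihydroxy-3,6-dimethylbenzoyl)oxy]methyl}-2,4-dihydroxy-3-methylbenzoic acid (CNP0110620.0)
Conditions: HCl (2 M), MeOH/THF (1:1), rt
Reagents that add atoms: none
Why: Acid-catalysed acetal cleavage of the four aryl methoxymethyl ethers via the methoxymethyl cation, which methanol captures as dimethoxymethane so that it does not alkylate the activated rings, while the doubly ortho-substituted benzoate ester and benzoic acid are sterically shielded from methanolysis and esterification at room temperature.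

**Compound list**
1 | 3,5-dihydroxy-4-methylbenzoic acid | Cc1c(O)cc(cc1O)C(=O)O | starting material
2 | methoxymethyl 3,5-bis(methoxymethoxy)-4-methylbenzoate | COCOC(=O)c1cc(OCOC)c(C)c(OCOC)c1 | intermediate
3 | [3,5-bis(methoxymethoxy)-4-methylphenyl]methanol | OCc1cc(OCOC)c(C)c(OCOC)c1 | intermediate
4 | [2-iodo-3,5-bis(methoxymethoxy)-4-methylphenyl]methanol | OCc1cc(OCOC)c(C)c(OCOC)c1I | intermediate
5 | 2-iodo-3,5-bis(methoxymethoxy)-4-methylbenzaldehyde | O=Cc1cc(OCOC)c(C)c(OCOC)c1I | intermediate
6 | 2,5-dimethylresorcinol | Cc1cc(O)c(C)c(O)c1 | starting material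
7 | N-[(2,4-dihydroxy-3,6-dimethylphenyl)methylidene]-N-methylmethanaminium chloride (not isolated) | C[N+](C)=Cc1c(C)cc(O)c(C)c1O.[Cl-] | intermediate
8 | 2,4-dihydroxy-3,6-dimethylbenzaldehyde | Cc1cc(O)c(C)c(O)c1C=O | intermediate
9 | 2,4-bis(methoxymethoxy)-3,6-dimethylbenzaldehyde | Cc1cc(OCOC)c(C)c(OCOC)c1C=O | intermediate
10 | dimethyl (1-diazo-2-oxopropyl)phosphonate | COP(=O)(OC)C(=[N+]=[N-])C(C)=O | starting material
11 | 2-ethynyl-3,5-bis(methoxymethoxy)-1,4-dimethylbenzene | Cc1cc(OCOC)c(C)c(OCOC)c1C#C | intermediate
12 | 2-{[2,4-bis(methoxymethoxy)-3,6-dimethylphenyl]ethynyl}-3,5-bis(methoxymethoxy)-4-methylbenzaldehyde | O=Cc1cc(OCOC)c(C)c(OCOC)c1C#Cc1c(C)cc(OCOC)c(C)c1OCOC | intermediate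
13 | 3-[2,4-bis(methoxymethoxy)-3,6-dimethylphenyl]-5,7-bis(methoxymethoxy)-6-methyl-1H-isochromene | COCOc1cc2c(c(OCOC)c1C)C=C(OC2)c1c(C)cc(OCOC)c(C)c1OCOC | intermediate
14 | {2-[hydroperoxy(methoxy)methyl]-3,5-bis(methoxymethoxy)-4-methylphenyl}methyl 2,4-bis(methoxymethoxy)-3,6-dimethylbenzoate (racemic, not isolated) | COCOc1cc(COC(=O)c2c(C)cc(OCOC)c(C)c2OCOC)c(C(OC)OO)c(OCOC)c1C | intermediate
15 | [2-formyl-3,5-bis(methoxymethoxy)-4-methylphenyl]methyl 2,4-bis(methoxymethoxy)-3,6-dimethylbenzoate | COCOc1cc(COC(=O)c2c(C)cc(OCOC)c(C)c2OCOC)c(C=O)c(OCOC)c1C | intermediate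
16 | 6-({[2,4-bis(methoxymethoxy)-3,6-dimethylbenzoyl]oxy}methyl)-2,4-bis(methoxymethoxy)-3-methylbenzoic acid | COCOc1cc(COC(=O)c2c(C)cc(OCOC)c(C)c2OCOC)c(C(=O)O)c(OCOC)c1C | intermediate
17 | 6-{[(2,4-dihydroxy-3,6-dimethylbenzoyl)oxy]methyl}-2,4-dihydroxy-3-methylbenzoic acid | Cc1cc(O)c(C)c(O)c1C(=O)OCc1cc(O)c(C)c(O)c1C(=O)O | target

**Count**
Total step count: 12. Longest linear sequence: 9 steps (1 → 2 → 3 → 4 → 5 → 12 → 13 → 15 → 16 → 17); the ring A branch (6 → 8 → 9 → 11) joins at step 8.

**Steps most likely to fail, with fallbacks**

Step 10 (ozonolysis). Ozone may not stop at the enol ether: with imperfect dosing it can go on to oxidise the two alkoxy-rich arene rings or the benzylic O–CH2 position, and a minor share of the primary ozonide may fragment in the reverse sense and lose the ester link. The fallback keeps the same C3=C4 cleavage but uses an oxidant that ignores alkoxybenzenes. It sets out from 13: dye-sensitised photooxygenation (O2, tetraphenylporphyrin, visible light, CH2Cl2, −78 °C) should add singlet oxygen across C3=C4 in a [2+2] sense, since the double bond has no allylic hydrogen for an ene reaction. This would give 3-[2,4-bis(methoxymethoxy)-3,6-dimethylphenyl]-5,7-bis(methoxymethoxy)-6-methyl-3,4-epidioxy-3,4-dihydro-1H-isochromene (cis-fused 1,2-dioxetane, racemic) F1. Warming F1 in toluene (60 °C) should bring about cycloreversion of the four-membered ring to the ester and formyl carbonyls, returning to the route at 15.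

Step 9 (cyclisation/reduction). Hydride transfer to the electron-rich, hindered benzopyrylium species may lag behind its formation, so that the cation is diverted by adventitious water or by transfer of a neighbouring methoxymethyl group onto the gold-activated alkyne. The fallback avoids the cation altogether and sets out from 12. NaBH4 (MeOH/THF, 0 °C) should reduce the aldehyde to [2-{[2,4-bis(methoxymethoxy)-3,6-dimethylphenyl]ethynyl}-3,5-bis(methoxymethoxy)-4-methylphenyl]methanol F2. Intramolecular hydroalkoxylation of F2 with Ph3PAuNTf2 (monovalent gold, 2 mol %, toluene, rt) should then close the pyran ring 6-endo, the slightly stronger donor ring A on the distal alkyne carbon favouring that mode over 5-exo, and the sequence returns to the route at 13.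

Step 8 (Sonogashira coupling). Both coupling sites are flanked by two ortho substituents, so transmetalation and reductive elimination may be slow enough for copper-mediated oxidative dimerisation of alkyne 11 to take over. The fallback removes copper, base and the free alkyne C–H, and sets out from 11. Deprotonation (n-BuLi, THF, −78 °C) and quenching with Bu3SnCl should give tributyl{[2,4-bis(methoxymethoxy)-3,6-dimethylphenyl]ethynyl}stannane F3. Stille coupling of F3 with iodide 5 (Pd(PPh3)4, toluene, 90 °C), in which alkynyl groups transfer from tin fastest of all, returns to the route at 12.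

**Further compounds**
F1 | step 10 | 3-[2,4-bis(methoxymethoxy)-3,6-dimethylphenyl]-5,7-bis(methoxymethoxy)-6-methyl-3,4-epidioxy-3,4-dihydro-1H-isochromene (cis-fused 1,2-dioxetane, racemic; one enantiomer drawn) | COCOc1cc2c(c(OCOC)c1C)[C@H]3OO[C@]3(OC2)c4c(C)cc(OCOC)c(C)c4OCOC
F2 | step 9 | [2-{[2,4-bis(methoxymethoxy)-3,6-dimethylphenyl]ethynyl}-3,5-bis(methoxymethoxy)-4-methylphenyl]methanol | OCc1cc(OCOC)c(C)c(OCOC)c1C#Cc1c(C)cc(OCOC)c(C)c1OCOC
F3 | step 8 | tributyl{[2,4-bis(methoxymethoxy)-3,6-dimethylphenyl]ethynyl}stannane | CCCC[Sn](CCCC)(CCCC)C#Cc1c(C)cc(OCOC)c(C)c1OCOC
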